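**Retrosynthetic overview** (eremophilane numbering: ring A = C1–C2–C3–C4–C5–C10, ring B = C5–C6=C7–C8(=O)–C9=C10, C11 = carbinol carbon)
1. Enabling feature: ring B is a cyclohexa-2,5-dienone with a quaternary C5 (no phenol tautomer). Its C8(=O)–C7=C6–C5 unit is a ring-opened cyclobutenone, and its C9=C10 edge, shared with ring A, is an alkyne whose tether (C1–C4) is ring A itself.
2. Last disconnection: the C3 ester, giving the bicyclic diol and (Z)-2-methyl-3-(methylsulfanyl)acrylic acid (from propargyl alcohol by anti-carbomagnesiation/iodination, oxidation and C–S coupling).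
3. Key disconnection: C8–C9 and C5–C10 together, giving a monocyclic cyclobutenone with a silyl-capped alkyne on its C5 side chain. Ni(0) C–C activation with strain release forms ring A (alkyne insertion), then ring B (reductive elimination), and the C5 stereocentre.
4. The four-membered ring (temporary, formed first) comes from a ketene/ynol ether [2+2] (C6–C7, C5–C8) and a reductive carbonyl transposition.
5. The ketene precursor acid comes from Brown (Z)-crotylboration of 5-(trimethylsilyl)pent-4-ynal (sets C3 and C4), hydroboration/oxidation and α-methylation.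

Key step: step 10

Remark: the nickel-bound intermediates 23 and 24 are drawn without ancillary ligands, and 20–22 are carried as mixtures of epimers at the quaternary carbon because that centre is expected to be planarised and reset in step 10.

**Step 1**
Reactants: 1 5-(trimethylsilyl)pent-4-yn-1-ol
Product: 2 5-(trimethylsilyl)pent-4-ynal
Conditions: TEMPO (10 mol%), PhI(OAc)2 (1.1 equiv), CH2Cl2, rt
Reagents that add atoms: none
Why: TEMPO/hypervalent-iodine oxidation of a primary alcohol should stop at the aldehyde and leave the silylalkyne untouched.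

**Step 2**
Reactants: 2 5-(trimethylsilyl)pent-4-ynal; 3 cis-but-2-ene
Product: 5 (3R,4R)-3-methyl-8-(trimethylsilyl)oct-1-en-7-yn-4-ol, via crotylborane 4 (not isolated)
Conditions: 3, KOt-Bu, n-BuLi, THF, −78 → −45 °C; (−)-Ipc2BOMe, −78 °C; BF3·OEt2; 2, −78 °C; then ethanolamine, rt
Reagents that add atoms: (−)-B-methoxydiisopinocampheylborane, COB([C@@H]1C[C@@H]2C[C@H]([C@H]1C)C2(C)C)[C@@H]1C[C@@H]2C[C@H]([C@H]1C)C2(C)C (boron and isopinocampheyl groups of 4 only)
Why: Brown crotylboration through a closed Zimmerman–Traxler chair, in which the Z geometry of the crotyl group gives the syn methyl/hydroxyl relationship and the (+)-α-pinene-derived isopinocampheyl groups direct attack to the si face of the aldehyde, so that C3 and C4 of the target are both set here.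

**Step 3**
Reactants: 5 (3R,4R)-3-methyl-8-(trimethylsilyl)oct-1-en-7-yn-4-ol
Product: 6 tert-butyldimethyl{[(3R,4R)-3-methyl-8-(trimethylsilyl)oct-1-en-7-yn-4-yl]oxy}silane
Conditions: TBSOTf, 2,6-lutidine, CH2Cl2, −78 → 0 °C
Reagents that add atoms: tert-butyldimethylsilyl trifluoromethanesulfonate, CC(C)(C)[Si](C)(C)OS(=O)(=O)C(F)(F)F
Why: Standard silylation of a hindered secondary alcohol with a silyl triflate, giving the bulky ether that later serves as an equatorial steering group.

**Step 4**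
Reactants: 6 tert-butyldimethyl{[(3R,4R)-3-methyl-8-(trimethylsilyl)oct-1-en-7-yn-4-yl]oxy}silane
Product: 8 (3R,4R)-4-[(tert-butyldimethylsilyl)oxy]-3-methyl-8-(trimethylsilyl)oct-7-yn-1-ol, via alkylborane 7 (not isolated)
Conditions: 9-BBN, THF, 0 °C → rt; then NaBO3·4H2O, H2O, rt
Reagents that add atoms: 9-borabicyclo[3.3.1]nonane, B1C2CCCC1CCC2 (boron group of 7 only); sodium perborate, [Na+].[O-]OB=O (oxygen of 8)
Why: Anti-Markovnikov hydroboration–oxidation, in which 9-BBN should add to the monosubstituted alkene much faster than to the internal silylalkyne and the mildly basic perborate oxidation should spare the alkynyl C–Si bond.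

**Step 5**
Reactants: 8 (3R,4R)-4-[(tert-butyldimethylsilyl)oxy]-3-methyl-8-(trimethylsilyl)oct-7-yn-1-ol
Product: 10 (3R,4R)-4-[(tert-butyldimethylsilyl)oxy]-3-methyl-8-(trimethylsilyl)oct-7-ynoic acid, via aldehyde 9 (not isolated)
Conditions: TEMPO (cat.), NaOCl (cat.), NaClO2, MeCN/phosphate buffer (pH 6.7), 35 °C
Reagents that add atoms: sodium chlorite, [Na+].[O-]Cl=O
Why: TEMPO/bleach-catalysed chlorite oxidation takes the primary alcohol through the aldehyde to the acid at near-neutral pH, where the silyl ether and the silylalkyne should survive.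

**Step 6**
Reactants: 10 (3R,4R)-4-[(tert-butyldimethylsilyl)oxy]-3-methyl-8-(trimethylsilyl)oct-7-ynoic acid
Product: 12 (2RS,3R,4R)-4-[(tert-butyldimethylsilyl)oxy]-2,3-dimethyl-8-(trimethylsilyl)oct-7-ynoic acid, via dilithium enediolate 11 (not isolated)
Conditions: LDA (2.2 equiv), THF, −78 → 0 °C; MeI, −78 °C → rt; aq. HCl work-up
Reagents that add atoms: lithium diisopropylamide, [Li]N(C(C)C)C(C)C (lithium of 11 only); iodomethane, CI
Why: C-Alkylation of a carboxylic acid dianion, whose new C2 centre (C5 of the target) forms as a mixture that is irrelevant because this carbon becomes the sp2 ketene carbon in step 8.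

**Step 7**
Reactants: 13 ethoxyethyne; 14 acetone
Product: 17 triethyl[(4-ethoxy-2-methylbut-3-yn-2-yl)oxy]silane, via lithium ethoxyacetylide 15 (not isolated), via lithium alkoxide 16 (not isolated)
Conditions: n-BuLi, THF, −78 °C; 14; then TESOTf, −78 → 0 °C
Reagents that add atoms: n-butyllithium, [Li]CCCC (lithium of 15 and 16 only); triethylsilyl trifluoromethanesulfonate, CC[Si](CC)(CC)OS(=O)(=O)C(F)(F)F
Why: Acetylide addition to a ketone followed by O-silylation of the tertiary alkoxide in the same flask, the protection being needed because the free ethoxyethynyl carbinol is prone to Meyer–Schuster rearrangement and would add to the ketene.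

**Step 8**
Reactants: 12 (2RS,3R,4R)-4-[(tert-butyldimethylsilyl)oxy]-2,3-dimethyl-8-(trimethylsilyl)oct-7-ynoic acid; 17 triethyl[(4-ethoxy-2-methylbut-3-yn-2-yl)oxy]silane
Product: 20 3-ethoxy-4-methyl-4-[(2R,3R)-3-[(tert-butyldimethylsilyl)oxy]-7-(trimethylsilyl)hept-6-yn-2-yl]-2-{2-[(triethylsilyl)oxy]propan-2-yl}cyclobut-2-en-1-one (both C4 epimers), via acid chloride 18 (not isolated), via ketene 19 (not isolated)
Conditions: 1-chloro-N,N,2-trimethylprop-1-en-1-amine, toluene, 0 °C → rt; then 17 (2 equiv), Et3N, 70 °C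
Reagents that add atoms: 1-chloro-N,N,2-trimethylprop-1-en-1-amine, CC(C)=C(Cl)N(C)C (chlorine of 18 only)
Why: Neutral acid chloride formation with the Ghosez reagent, dehydrochlorination to the methyl(alkyl)ketene and thermal [2+2] ketene–alkynyl ether cycloaddition, in which the ketene carbonyl carbon bonds to the alkyne carbon β to oxygen, so that the silyloxyisopropyl group ends up at C2 and the ethoxy group at C3 of the cyclobutenone.

**Step 9**
Reactants: 20 3-ethoxy-4-methyl-4-[(2R,3R)-3-[(tert-butyldimethylsilyl)oxy]-7-(trimethylsilyl)hept-6-yn-2-yl]-2-{2-[(triethylsilyl)oxy]propan-2-yl}cyclobut-2-en-1-one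
Product: 22 4-methyl-4-[(2R,3R)-3-[(tert-butyldimethylsilyl)oxy]-7-(trimethylsilyl)hept-6-yn-2-yl]-2-{2-[(triethylsilyl)oxy]propan-2-yl}cyclobut-2-en-1-one (both C4 epimers), via cyclobutenol 21 (not isolated)
Conditions: DIBAL-H, CH2Cl2, −78 °C; then aq. oxalic acid, Et2O, 0 °C
Reagents that add atoms: water, O (oxygen of the new carbonyl group)
Why: 1,2-Reduction of the vinylogous ester and mild acid hydrolysis with allylic transposition (Stork–Danheiser-type) should move the carbonyl next to the quaternary carbon (it becomes C8) and leave C6 as a CH.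

**Step 10**
Reactants: 22 4-methyl-4-[(2R,3R)-3-[(tert-butyldimethylsilyl)oxy]-7-(trimethylsilyl)hept-6-yn-2-yl]-2-{2-[(triethylsilyl)oxy]propan-2-yl}cyclobut-2-en-1-one
Product: 25 (4aR,5R,6R)-6-[(tert-butyldimethylsilyl)oxy]-4a,5-dimethyl-3-{2-[(triethylsilyl)oxy]propan-2-yl}-1-(trimethylsilyl)-5,6,7,8-tetrahydronaphthalen-2(4aH)-one, via nickelacyclopentenone 23 (not isolated), via nickelacycloheptadienone 24 (not isolated)
Conditions: Ni(cod)2 (10 mol%), PPh3 (20 mol%), toluene (0.02 M), 0 °C → rt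
Reagents that add atoms: bis(1,5-cyclooctadiene)nickel(0), C1=CCCC=CCC1.C1=CCCC=CCC1.[Ni] (nickel of 23 and 24 only; catalyst)
Why: Proposed new method: Ni(0) is expected to add oxidatively to the strained acyl–allyl bond C8–C5 of 22, well below the temperature of thermal ring opening, to give nickelacycle 23, whose η4-vinylketene (acyl/η3-allyl) form makes C5 planar so that both C5 epimers of 22 should drain into one equilibrating set of complexes; the tethered silylalkyne then inserts into the Ni–C5 bond (C5–C10 formed, ring A closed 6-exo-dig, silicon-bearing C9 on nickel) to give 24, and acyl–alkenyl reductive elimination forms C8–C9 and closes the six-membered ring B. The closest known reaction type is the Ni(0)-catalysed [4+2] benzannulation of cyclobutenones with alkynes (and the related Rh-catalysed cut-and-sew carboacylations), here made intramolecular and run on a 4,4-disubstituted cyclobutenone so that the product is a cyclohexa-2,5-dienone that cannot tautomerise to a phenol. The new C5 stereocentre is controlled by the existing C3 and C4 centres: in the chair-like insertion transition structure the C4 methyl and C3 silyloxy groups are both equatorial and the C5 methyl is axial and cis to the C4 methyl, whereas the C5 epimer would need a syn-diaxial C5-methyl/C3-silyloxy pair. Regioselectivity is enforced by the four-atom tether (the reverse insertion would give a bridged anti-Bredt dienone), insertion should beat alkyne oligomerisation because of the TMS cap and the intramolecular setting, and the low temperature keeps the free vinylketene and its 1,5-hydrogen shift to a dienal out of play. Release of the cyclobutenone ring strain drives the C–C cleavage, and one operation delivers both six-membered rings, the cross-conjugated dienone and the quaternary stereocentre.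

**Step 11**
Reactants: 25 (4aR,5R,6R)-6-[(tert-butyldimethylsilyl)oxy]-4a,5-dimethyl-3-{2-[(triethylsilyl)oxy]propan-2-yl}-1-(trimethylsilyl)-5,6,7,8-tetrahydronaphthalen-2(4aH)-one
Product: 26 (4aR,5R,6R)-6-hydroxy-3-(2-hydroxypropan-2-yl)-4a,5-dimethyl-5,6,7,8-tetrahydronaphthalen-2(4aH)-one
Conditions: TBAF (5 equiv), THF, 0 °C → rt; aq. NH4Cl
Reagents that add atoms: none
Why: Fluoride should cleave both silyl ethers and also the C9–Si bond, since a vinylsilane α to a carbonyl undergoes ready protodesilylation, so one operation reveals the diol and C9–H.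

**Step 12**
Reactants: 27 prop-2-yn-1-ol
Product: 29 (2Z)-3-iodo-2-methylprop-2-en-1-ol, via magnesium chelate 28 (not isolated)
Conditions: MeMgBr (2.5 equiv), CuI (10 mol%), THF, −10 °C → rt; then I2, −78 → 0 °C; aq. NH4Cl
Reagents that add atoms: methylmagnesium bromide, C[Mg]Br (methyl group; magnesium of 28); iodine, II
Why: Copper-catalysed anti-carbomagnesiation of propargyl alcohol, in which the magnesium alkoxide directs methyl to C2 and magnesium to C3 within a five-membered chelate, and iodinolysis with retention gives the Z iodide (iodine cis to CH2OH).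

**Step 13**
Reactants: 29 (2Z)-3-iodo-2-methylprop-2-en-1-ol
Product: 31 (2Z)-3-iodo-2-methylprop-2-enoic acid, via enal 30 (not isolated)
Conditions: TEMPO (cat.), NaOCl (cat.), NaClO2, MeCN/phosphate buffer (pH 6.7), 35 °C
Reagents that add atoms: sodium chlorite, [Na+].[O-]Cl=O
Why: The same buffered TEMPO/chlorite oxidation as in step 5 should convert the allylic alcohol into the acid without touching the alkene geometry.

**Step 14**
Reactants: 31 (2Z)-3-iodo-2-methylprop-2-enoic acid
Product: 32 (2Z)-2-methyl-3-(methylsulfanyl)prop-2-enoic acid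
Conditions: NaSMe (2.5 equiv), CuI (10 mol%), DMF, 50 °C; then aq. HCl
Reagents that add atoms: sodium methanethiolate, C[S-].[Na+]
Why: Carboxylate-assisted copper-catalysed (Ullmann-type) vinylic C–S coupling, equivalent to addition–elimination on a β-iodoacrylate, proceeds with retention, so sulfur ends up cis to the carboxyl group (Z).

**Step 15**
Reactants: 26 (4aR,5R,6R)-6-hydroxy-3-(2-hydroxypropan-2-yl)-4a,5-dimethyl-5,6,7,8-tetrahydronaphthalen-2(4aH)-one; 32 (2Z)-2-methyl-3-(methylsulfanyl)prop-2-enoic acid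
Product: 34 (4aR,5R,6R)-3-(2-hydroxypropan-2-yl)-4a,5-dimethyl-2-oxo-2,4a,5,6,7,8-hexahydronaphthalen-6-yl (2Z)-2-methyl-3-(methylsulfanyl)prop-2-enoate (CNP0150028.1), via mixed anhydride 33 (not isolated)
Conditions: 32, 2,4,6-trichlorobenzoyl chloride, Et3N, THF, rt; then 26, DMAP, toluene, rt
Reagents that add atoms: 2,4,6-trichlorobenzoyl chloride, O=C(Cl)c1c(Cl)cc(Cl)cc1Cl (aroyl group of 33 only)
Why: Yamaguchi esterification should acylate the secondary C3 hydroxyl while the tertiary C11 hydroxyl stays inert, and the C3 configuration is retained because its C–O bond is not broken.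

**Compound list**
1 | 5-(trimethylsilyl)pent-4-yn-1-ol | C[Si](C)(C)C#CCCCO | starting material
2 | 5-(trimethylsilyl)pent-4-ynal | C[Si](C)(C)C#CCCC=O | intermediate
3 | cis-but-2-ene | C/C=C\C | starting material
4 | (−)-B-[(2Z)-but-2-en-1-yl]diisopinocampheylborane | C/C=C\CB([C@@H]1C[C@@H]2C[C@H]([C@H]1C)C2(C)C)[C@@H]1C[C@@H]2C[C@H]([C@H]1C)C2(C)C | intermediate
5 | (3R,4R)-3-methyl-8-(trimethylsilyl)oct-1-en-7-yn-4-ol | C[Si](C)(C)C#CCC[C@@H](O)[C@H](C)C=C | intermediate
6 | tert-butyldimethyl{[(3R,4R)-3-methyl-8-(trimethylsilyl)oct-1-en-7-yn-4-yl]oxy}silane | C[Si](C)(C)C#CCC[C@@H](O[Si](C)(C)C(C)(C)C)[C@H](C)C=C | intermediate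
7 | 9-[(3R,4R)-4-[(tert-butyldimethylsilyl)oxy]-3-methyl-8-(trimethylsilyl)oct-7-yn-1-yl]-9-borabicyclo[3.3.1]nonane | C[Si](C)(C)C#CCC[C@@H](O[Si](C)(C)C(C)(C)C)[C@H](C)CCB1C2CCCC1CCC2 | intermediate
8 | (3R,4R)-4-[(tert-butyldimethylsilyl)oxy]-3-methyl-8-(trimethylsilyl)oct-7-yn-1-ol | C[Si](C)(C)C#CCC[C@@H](O[Si](C)(C)C(C)(C)C)[C@H](C)CCO | intermediate
9 | (3R,4R)-4-[(tert-butyldimethylsilyl)oxy]-3-methyl-8-(trimethylsilyl)oct-7-ynal | C[Si](C)(C)C#CCC[C@@H](O[Si](C)(C)C(C)(C)C)[C@H](C)CC=O | intermediate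
10 | (3R,4R)-4-[(tert-butyldimethylsilyl)oxy]-3-methyl-8-(trimethylsilyl)oct-7-ynoic acid | C[Si](C)(C)C#CCC[C@@H](O[Si](C)(C)C(C)(C)C)[C@H](C)CC(=O)O | intermediate
11 | dilithium (3R,4R)-4-[(tert-butyldimethylsilyl)oxy]-3-methyl-8-(trimethylsilyl)oct-1-en-7-yne-1,1-diolate | C[Si](C)(C)C#CCC[C@@H](O[Si](C)(C)C(C)(C)C)[C@H](C)C=C([O-])[O-].[Li+].[Li+] | intermediate
12 | (2RS,3R,4R)-4-[(tert-butyldimethylsilyl)oxy]-2,3-dimethyl-8-(trimethylsilyl)oct-7-ynoic acid | C[Si](C)(C)C#CCC[C@@H](O[Si](C)(C)C(C)(C)C)[C@H](C)C(C)C(=O)O | intermediate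
13 | ethoxyethyne | C#COCC | starting material
14 | acetone | CC(C)=O | starting material
15 | lithium ethoxyacetylide | [Li]C#COCC | intermediate
16 | lithium 4-ethoxy-2-methylbut-3-yn-2-olate | CCOC#CC(C)(C)[O-].[Li+] | intermediate
17 | triethyl[(4-ethoxy-2-methylbut-3-yn-2-yl)oxy]silane | CCOC#CC(C)(C)O[Si](CC)(CC)CC | intermediate
18 | (2RS,3R,4R)-4-[(tert-butyldimethylsilyl)oxy]-2,3-dimethyl-8-(trimethylsilyl)oct-7-ynoyl chloride | C[Si](C)(C)C#CCC[C@@H](O[Si](C)(C)C(C)(C)C)[C@H](C)C(C)C(=O)Cl | intermediate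
19 | (3R,4R)-4-[(tert-butyldimethylsilyl)oxy]-2,3-dimethyl-8-(trimethylsilyl)oct-1-en-7-yn-1-one (ketene) | C[Si](C)(C)C#CCC[C@@H](O[Si](C)(C)C(C)(C)C)[C@H](C)C(C)=C=O | intermediate
20 | 3-ethoxy-4-methyl-4-[(2R,3R)-3-[(tert-butyldimethylsilyl)oxy]-7-(trimethylsilyl)hept-6-yn-2-yl]-2-{2-[(triethylsilyl)oxy]propan-2-yl}cyclobut-2-en-1-one (both C4 epimers) | CCOC1=C(C(C)(C)O[Si](CC)(CC)CC)C(=O)C1(C)[C@@H](C)[C@@H](CCC#C[Si](C)(C)C)O[Si](C)(C)C(C)(C)C | intermediate
21 | 3-ethoxy-4-methyl-4-[(2R,3R)-3-[(tert-butyldimethylsilyl)oxy]-7-(trimethylsilyl)hept-6-yn-2-yl]-2-{2-[(triethylsilyl)oxy]propan-2-yl}cyclobut-2-en-1-ol | CCOC1=C(C(C)(C)O[Si](CC)(CC)CC)C(O)C1(C)[C@@H](C)[C@@H](CCC#C[Si](C)(C)C)O[Si](C)(C)C(C)(C)C | intermediate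
22 | 4-methyl-4-[(2R,3R)-3-[(tert-butyldimethylsilyl)oxy]-7-(trimethylsilyl)hept-6-yn-2-yl]-2-{2-[(triethylsilyl)oxy]propan-2-yl}cyclobut-2-en-1-one (both C4 epimers) | O=C1C(C(C)(C)O[Si](CC)(CC)CC)=CC1(C)[C@@H](C)[C@@H](CCC#C[Si](C)(C)C)O[Si](C)(C)C(C)(C)C | intermediate
23 | nickelacyclopentenone from C8–C5 insertion (ligands omitted) | O=C1[Ni]C(C)([C@@H](C)[C@@H](CCC#C[Si](C)(C)C)O[Si](C)(C)C(C)(C)C)C=C1C(C)(C)O[Si](CC)(CC)CC | intermediate
24 | nickelacycloheptadienone after alkyne insertion (ligands omitted) | CC(C)(C)[Si](C)(C)O[C@@H]1CCC2=C([Si](C)(C)C)[Ni]C(=O)C(C(C)(C)O[Si](CC)(CC)CC)=C[C@]2(C)[C@H]1C | intermediate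
25 | (4aR,5R,6R)-6-[(tert-butyldimethylsilyl)oxy]-4a,5-dimethyl-3-{2-[(triethylsilyl)oxy]propan-2-yl}-1-(trimethylsilyl)-5,6,7,8-tetrahydronaphthalen-2(4aH)-one | CC(C)(C)[Si](C)(C)O[C@@H]1CCC2=C([Si](C)(C)C)C(=O)C(C(C)(C)O[Si](CC)(CC)CC)=C[C@]2(C)[C@H]1C | intermediate
26 | (4aR,5R,6R)-6-hydroxy-3-(2-hydroxypropan-2-yl)-4a,5-dimethyl-5,6,7,8-tetrahydronaphthalen-2(4aH)-one | O[C@@H]1CCC2=CC(=O)C(C(C)(C)O)=C[C@]2(C)[C@H]1C | intermediate
27 | prop-2-yn-1-ol | C#CCO | starting material
28 | 4-methyl-2,5-dihydro-1,2-oxamagnesole (cyclic (Z)-alkenylmagnesium alkoxide) | CC1=C[Mg]OC1 | intermediate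
29 | (2Z)-3-iodo-2-methylprop-2-en-1-ol | OC/C(C)=C\I | intermediate
30 | (2Z)-3-iodo-2-methylprop-2-enal | O=C/C(C)=C\I | intermediate
31 | (2Z)-3-iodo-2-methylprop-2-enoic acid | OC(=O)/C(C)=C\I | intermediate
32 | (2Z)-2-methyl-3-(methylsulfanyl)prop-2-enoic acid | CS/C=C(/C)C(=O)O | intermediate
33 | (2Z)-2-methyl-3-(methylsulfanyl)prop-2-enoic 2,4,6-trichlorobenzoic anhydride | CS/C=C(/C)C(=O)OC(=O)c1c(Cl)cc(Cl)cc1Cl | intermediate
34 | (4aR,5R,6R)-3-(2-hydroxypropan-2-yl)-4a,5-dimethyl-2-oxo-2,4a,5,6,7,8-hexahydronaphthalen-6-yl (2Z)-2-methyl-3-(methylsulfanyl)prop-2-enoate | CS/C=C(/C)C(=O)O[C@@H]1CCC2=CC(=O)C(C(C)(C)O)=C[C@]2(C)[C@H]1C | target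

**Step count**
Total: 15 steps. Longest linear sequence: 11 steps (1, 2, 3, 4, 5, 6, 8, 9, 10, 11, 15).

**Steps most likely to fail**

1. Step 10 (Proposed new method). What may go wrong: incomplete stereoconvergence, because if the nickel-bound vinylketene diastereomers do not interconvert faster than alkyne insertion, each C5 epimer of 22 is carried through stereospecifically and C5 is set without control. Decarbonylation of the acylnickel or alkyne oligomerisation may also outrun insertion.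
Fallback (sets out from 12, returns at 26): Michael addition/aldol condensation of an α-branched aldehyde with an ynone, the classical entry to 4,4-disubstituted cyclohexadienones, which forms C5–C10 and C6=C7 instead. Acid 12 is reduced (LiAlH4, THF, 0 °C) to (2RS,3R,4R)-4-[(tert-butyldimethylsilyl)oxy]-2,3-dimethyl-8-(trimethylsilyl)oct-7-yn-1-ol F1, and the alkynylsilane is cleaved (K2CO3, MeOH) to (2RS,3R,4R)-4-[(tert-butyldimethylsilyl)oxy]-2,3-dimethyloct-7-yn-1-ol F2. Commercial ethyl 3-hydroxy-3-methylbutanoate is silylated (TESOTf, 2,6-lutidine) to ethyl 3-methyl-3-[(triethylsilyl)oxy]butanoate F3 and converted (MeNHOMe·HCl, i-PrMgCl, THF, −20 °C) into N-methoxy-N,3-dimethyl-3-[(triethylsilyl)oxy]butanamide F4. The dilithio derivative of F2 (n-BuLi, 2.1 equiv, THF, −78 °C) is acylated with F4 to (9R,10R,11RS)-9-[(tert-butyldimethylsilyl)oxy]-12-hydroxy-2,10,11-trimethyl-2-[(triethylsilyl)oxy]dodec-5-yn-4-one F5, whose primary alcohol is oxidised (Dess–Martin periodinane) to (2RS,3R,4R)-4-[(tert-butyldimethylsilyl)oxy]-2,3,11-trimethyl-9-oxo-11-[(triethylsilyl)oxy]dodec-7-ynal F6. Pyrrolidine/AcOH (MeCN, rt → 60 °C) should effect 6-exo-dig enamine Michael addition of C5 to the ynone, under the same chair-like control by the C4 methyl and C3 silyloxy groups, followed by aldol condensation of C7 with the C6 aldehyde. This gives (4aR,5R,6R)-6-[(tert-butyldimethylsilyl)oxy]-4a,5-dimethyl-3-{2-[(triethylsilyl)oxy]propan-2-yl}-5,6,7,8-tetrahydronaphthalen-2(4aH)-one F7, and TBAF then gives 26.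

2. Step 8. What may go wrong: slow dehydrochlorination of the branched acid chloride and steric retardation of the cycloaddition at the alkyne carbon that bears the tertiary silyloxy group, so that ketene dimerisation, lactonisation of the γ-silyloxy acid chloride or thermal decomposition of the ynol ether takes over.
Fallback (sets out from 12, returns at 22): the alkyne partner is replaced by an unhindered enol ether and the carbinol is installed by aldol, so no carbonyl transposition is needed (the acid carbon then becomes C8). Ketene 19 is generated as in step 8 but in ethyl vinyl ether (sealed tube, 70 °C), giving by ketene–enol ether [2+2] 3-ethoxy-2-methyl-2-[(2R,3R)-3-[(tert-butyldimethylsilyl)oxy]-7-(trimethylsilyl)hept-6-yn-2-yl]cyclobutan-1-one F8. Its only enolisable position is deprotonated (LDA, THF, −78 °C) and added to acetone to give 3-ethoxy-4-(2-hydroxypropan-2-yl)-2-methyl-2-[(2R,3R)-3-[(tert-butyldimethylsilyl)oxy]-7-(trimethylsilyl)hept-6-yn-2-yl]cyclobutan-1-one F9. Silylation (TESOTf, 2,6-lutidine) gives 3-ethoxy-2-methyl-2-[(2R,3R)-3-[(tert-butyldimethylsilyl)oxy]-7-(trimethylsilyl)hept-6-yn-2-yl]-4-{2-[(triethylsilyl)oxy]propan-2-yl}cyclobutan-1-one F10, and DBU-induced β-elimination of ethanol delivers 22.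

3. Step 15. What may go wrong: Z-to-E isomerisation of the β-(methylsulfanyl)acrylate through reversible conjugate addition of DMAP or chloride to the activated acid, together with slow acylation of the hindered secondary hydroxyl.
Fallback (sets out from 26 and 31, returns at 34): the C–S bond is formed last. Diol 26 is acylated under the same Yamaguchi conditions with the geometrically robust iodo acid 31 to give (4aR,5R,6R)-3-(2-hydroxypropan-2-yl)-4a,5-dimethyl-2-oxo-2,4a,5,6,7,8-hexahydronaphthalen-6-yl (2Z)-3-iodo-2-methylprop-2-enoate F11. Addition–elimination with NaSMe (1.05 equiv, THF, −20 °C), which proceeds with retention on β-halo acrylates, then gives 34.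

**Further compounds**
F1 | step 10 | (2RS,3R,4R)-4-[(tert-butyldimethylsilyl)oxy]-2,3-dimethyl-8-(trimethylsilyl)oct-7-yn-1-ol | C[Si](C)(C)C#CCC[C@@H](O[Si](C)(C)C(C)(C)C)[C@H](C)C(C)CO
F2 | step 10 | (2RS,3R,4R)-4-[(tert-butyldimethylsilyl)oxy]-2,3-dimethyloct-7-yn-1-ol | C#CCC[C@@H](O[Si](C)(C)C(C)(C)C)[C@H](C)C(C)CO
F3 | step 10 | ethyl 3-methyl-3-[(triethylsilyl)oxy]butanoate | CCOC(=O)CC(C)(C)O[Si](CC)(CC)CC
F4 | step 10 | N-methoxy-N,3-dimethyl-3-[(triethylsilyl)oxy]butanamide | CON(C)C(=O)CC(C)(C)O[Si](CC)(CC)CC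
F5 | step 10 | (9R,10R,11RS)-9-[(tert-butyldimethylsilyl)oxy]-12-hydroxy-2,10,11-trimethyl-2-[(triethylsilyl)oxy]dodec-5-yn-4-one | CC(C)(O[Si](CC)(CC)CC)CC(=O)C#CCC[C@@H](O[Si](C)(C)C(C)(C)C)[C@H](C)C(C)CO
F6 | step 10 | (2RS,3R,4R)-4-[(tert-butyldimethylsilyl)oxy]-2,3,11-trimethyl-9-oxo-11-[(triethylsilyl)oxy]dodec-7-ynal | CC(C)(O[Si](CC)(CC)CC)CC(=O)C#CCC[C@@H](O[Si](C)(C)C(C)(C)C)[C@H](C)C(C)C=O
F7 | step 10 | (4aR,5R,6R)-6-[(tert-butyldimethylsilyl)oxy]-4a,5-dimethyl-3-{2-[(triethylsilyl)oxy]propan-2-yl}-5,6,7,8-tetrahydronaphthalen-2(4aH)-one | CC(C)(C)[Si](C)(C)O[C@@H]1CCC2=CC(=O)C(C(C)(C)O[Si](CC)(CC)CC)=C[C@]2(C)[C@H]1C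
F8 | step 8 | 3-ethoxy-2-methyl-2-[(2R,3R)-3-[(tert-butyldimethylsilyl)oxy]-7-(trimethylsilyl)hept-6-yn-2-yl]cyclobutan-1-one | CCOC1CC(=O)C1(C)[C@@H](C)[C@@H](CCC#C[Si](C)(C)C)O[Si](C)(C)C(C)(C)C
F9 | step 8 | 3-ethoxy-4-(2-hydroxypropan-2-yl)-2-methyl-2-[(2R,3R)-3-[(tert-butyldimethylsilyl)oxy]-7-(trimethylsilyl)hept-6-yn-2-yl]cyclobutan-1-one | CCOC1C(C(C)(C)O)C(=O)C1(C)[C@@H](C)[C@@H](CCC#C[Si](C)(C)C)O[Si](C)(C)C(C)(C)C
F10 | step 8 | 3-ethoxy-2-methyl-2-[(2R,3R)-3-[(tert-butyldimethylsilyl)oxy]-7-(trimethylsilyl)hept-6-yn-2-yl]-4-{2-[(triethylsilyl)oxy]propan-2-yl}cyclobutan-1-one | CCOC1C(C(C)(C)O[Si](CC)(CC)CC)C(=O)C1(C)[C@@H](C)[C@@H](CCC#C[Si](C)(C)C)O[Si](C)(C)C(C)(C)C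
F11 | step 15 | (4aR,5R,6R)-3-(2-hydroxypropan-2-yl)-4a,5-dimethyl-2-oxo-2,4a,5,6,7,8-hexahydronaphthalen-6-yl (2Z)-3-iodo-2-methylprop-2-enoate | I/C=C(/C)C(=O)O[C@@H]1CCC2=CC(=O)C(C(C)(C)O)=C[C@]2(C)[C@H]1C
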